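**Retrosynthetic overview**
1. The plan rests on ring A. C8a–O, C4a–C4 (the acyl carbon) and C5–heptyl occupy three adjacent ring carbons, and the C7 oxygen lies para to C4a. This is the pattern of a 2,4-dialkoxy-1-iodobenzene with one free ortho C–H.
2. Key disconnection: C5–heptyl and C4a–C4 are cut together. This leads back to 2,4-bis(benzyloxy)-1-iodobenzene, 1-bromoheptane and a ring-B vinyl ketone (Pd/norbornene ortho-alkylation with ipso Heck coupling).
3. The resulting enone is raised to the C2/C4 1,3-diketone by conjugate borylation–oxidation at C4, followed by oxidation of the alcohol.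
4. Rings A and B are bought as arenes (resorcinol, orsellinic acid). The only ring made is the dihydropyranone, closed last (O1–C2) when hydrogenolysis frees the C8a phenol.
5. C2 is a labile hemiketal carbon, so (R) is fixed at the very end by crystallisation-induced transformation of a chiral ammonium salt of the ring-B acid.

Key step: step 7

Remark 1: C2 epimerises through the ring-opened 1,3-diketone, so it is set only in the last two steps; the fully deprotected compound is assumed to rest as the 2-hydroxychroman-4-one, the form drawn for the target.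
Remark 2: which hand of the amine pairs with the (R)-acid in the less soluble salt cannot be predicted; one of the two must by mirror symmetry deliver the (R)-acid salt, and that one is meant.

**Step 1**
Reactants: 1 resorcinol
Product: 2 1,3-bis(benzyloxy)benzene
Conditions: BnBr (2.2 equiv), K2CO3, DMF, 60 °C
Reagents that add atoms: benzyl bromide, BrCc1ccccc1
Why: Williamson ether synthesis in which both phenoxides are O-alkylated by the reactive benzylic bromide, benzyl being chosen so that every protecting group of the route falls in one neutral hydrogenolysis.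

**Step 2**
Reactants: 2 1,3-bis(benzyloxy)benzene
Product: 3 2,4-bis(benzyloxy)-1-iodobenzene
Conditions: NIS (1.0 equiv), MeCN, 0 °C → rt, dark
Reagents that add atoms: N-iodosuccinimide, O=C1CCC(=O)N1I
Why: Electrophilic aromatic iodination goes to the position ortho to one and para to the other benzyloxy group, because the carbon between the two ethers is too crowded and one equivalent of NIS limits di-iodination.

**Step 3**
Reactants: 4 orsellinic acid (2,4-dihydroxy-6-methylbenzoic acid)
Product: 5 benzyl 2,4-bis(benzyloxy)-6-methylbenzoate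
Conditions: BnBr (3.5 equiv), K2CO3, DMF, rt → 60 °C
Reagents that add atoms: benzyl bromide, BrCc1ccccc1
Why: Williamson and carboxylate alkylation in which the carboxylate and the free para phenol react first, which removes the risk of decarboxylation, and gentle heating then brings in the hydrogen-bonded ortho phenol.

**Step 4**
Reactants: 5 benzyl 2,4-bis(benzyloxy)-6-methylbenzoate
Product: 7 2-[3,5-bis(benzyloxy)-2-(benzyloxycarbonyl)phenyl]acetic acid, via benzylic lithium species 6 (not isolated)
Conditions: LiN(i-Pr)2 (commercial solution, 1.2 equiv), THF, −78 °C (5 added to the base); dry CO2, −78 → 0 °C; 1 M HCl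
Reagents that add atoms: carbon dioxide, O=C=O; lithium diisopropylamide (Li in 6 only), [Li]N(C(C)C)C(C)C
Why: Lateral lithiation of an ortho-toluate followed by carboxylation works because the ester-conjugated methyl group is the most acidic site, adding 5 to the base keeps free ester away from the anion and so holds down self-condensation, and the lithium carboxylate formed is inert to further attack.

**Step 5**
Reactants: 7 2-[3,5-bis(benzyloxy)-2-(benzyloxycarbonyl)phenyl]acetic acid
Product: 8 benzyl 2,4-bis(benzyloxy)-6-{2-[methoxy(methyl)amino]-2-oxoethyl}benzoate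
Conditions: MeNH(OMe)·HCl, EDC·HCl, HOBt (cat.), N-methylmorpholine, CH2Cl2, 0 °C → rt
Reagents that add atoms: N,O-dimethylhydroxylamine hydrochloride, CNOC.Cl
Why: Carbodiimide amide coupling (Weinreb amide formation) engages the only free, unhindered aliphatic acid and leaves the doubly ortho-substituted benzyl ester untouched.

**Step 6**
Reactants: 8 benzyl 2,4-bis(benzyloxy)-6-{2-[methoxy(methyl)amino]-2-oxoethyl}benzoate
Product: 9 benzyl 2,4-bis(benzyloxy)-6-(2-oxobut-3-en-1-yl)benzoate
Conditions: CH2=CHMgBr (2.5 equiv), THF, −78 → −20 °C; inverse quench into cold 1 M HCl; kept cold with a trace of BHT and used promptly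
Reagents that add atoms: vinylmagnesium bromide, C=C[Mg]Br
Why: In this Weinreb ketone synthesis the magnesium chelate of the adduct stops the reaction at one addition, the crowded benzoate is inert at low temperature, excess Grignard reagent covers some α-deprotonation, and the inverse acidic quench protonates the released MeNH(OMe) before it can add to the new vinyl ketone.

**Step 7**
Reactants: 3 2,4-bis(benzyloxy)-1-iodobenzene; 10 1-bromoheptane; 9 benzyl 2,4-bis(benzyloxy)-6-(2-oxobut-3-en-1-yl)benzoate
Product: 11 benzyl 2,4-bis(benzyloxy)-6-[(3E)-4-(2,4-bis(benzyloxy)-6-heptylphenyl)-2-oxobut-3-en-1-yl]benzoate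
Conditions: Pd(OAc)2 (10 mol %), P(2-furyl)3 (20 mol %), norbornene (3 equiv), K2CO3 (4 equiv), 3 (1.5 equiv), 10 (4 equiv), 9 (1.0 equiv, in portions), degassed DMA, 60 °C
Reagents that add atoms: none
Why: Zerovalent palladium inserts into the C4a–I bond of 3, strained norbornene carbopalladates the arylpalladium species ahead of the enone, and carbonate-assisted C–H palladation at the single free ortho position (the future C5) closes an aryl–norbornyl palladacycle, which takes up 10 by oxidative addition to tetravalent palladium and reductively eliminates the C5–heptyl bond. With both ortho positions then occupied, steric strain forces β-carbon elimination of norbornene, and the freed arylpalladium species inserts the CH2 terminus of 9 and loses hydride (Mizoroki–Heck), which makes C4a–C4. The closest known reaction type is this one itself, the Catellani ortho-alkylation/ipso-Heck sequence, established for ortho-alkoxy aryl iodides, primary alkyl bromides and vinyl ketones or acrylates. No ring closes and no stereocentre forms; the E geometry follows from syn insertion, bond rotation and syn β-hydride elimination with the bulky aryl group anti to the acyl group. The step needs one alkylation at C5 before any Heck event: the C8a benzyloxy group blocks the other ortho site, excess norbornene plus portionwise addition of 9 suppresses direct Heck coupling of the unalkylated aryl, and norbornene can leave only after di-ortho substitution. Since 9 and 11 hold an enolisable ArCH2C(=O) unit beside an ester, sparingly soluble K2CO3 at 60 °C replaces hotter Cs2CO3 protocols so that self-Michael addition, C-heptylation and enolate attack on the ester stay slow, and fast enone insertion outruns C–H arylation of the neighbouring benzyl ether.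

**Step 8**
Reactants: 11 benzyl 2,4-bis(benzyloxy)-6-[(3E)-4-(2,4-bis(benzyloxy)-6-heptylphenyl)-2-oxobut-3-en-1-yl]benzoate
Product: 13 benzyl 2,4-bis(benzyloxy)-6-[4-(2,4-bis(benzyloxy)-6-heptylphenyl)-4-hydroxy-2-oxobutyl]benzoate (racemic), via C4 pinacol boronate 12 (not isolated)
Conditions: CuCl (5 mol %), DPEphos (5 mol %), NaOt-Bu (10 mol %), B2pin2 (1.2 equiv), MeOH (2 equiv), THF, rt; then NaBO3·4H2O, THF–H2O, 0 °C → rt; taken on crude
Reagents that add atoms: bis(pinacolato)diboron (Bpin in 12), CC1(C)OB(OC1(C)C)B1OC(C)(C)C(C)(C)O1; sodium perborate (O on C4 of 13), [Na+].[Na+].O[B-]1(O)OO[B-](O)(O)OO1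
Why: Copper-catalysed conjugate borylation of an enone (a ligated Cu–Bpin species delivers boron to the β-carbon C4 and MeOH protonates the copper enolate) followed by perborate oxidation of the C–B bond places oxygen on C4 only, and the racemic C4 carbinol centre is erased in step 9.

**Step 9**
Reactants: 13 benzyl 2,4-bis(benzyloxy)-6-[4-(2,4-bis(benzyloxy)-6-heptylphenyl)-4-hydroxy-2-oxobutyl]benzoate
Product: 14 benzyl 2,4-bis(benzyloxy)-6-[4-(2,4-bis(benzyloxy)-6-heptylphenyl)-2,4-dioxobutyl]benzoate
Conditions: IBX (2 equiv), EtOAc, 75 °C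
Reagents that add atoms: none
Why: IBX oxidation of a β-hydroxy ketone is known to stop at the β-diketone without attacking the central CH2, and it spares benzyl ethers and the benzyl ester.

**Step 10**
Reactants: 14 benzyl 2,4-bis(benzyloxy)-6-[4-(2,4-bis(benzyloxy)-6-heptylphenyl)-2,4-dioxobutyl]benzoate
Product: 16 rac-2-{[5-heptyl-2,7-dihydroxy-4-oxo-3,4-dihydro-2H-chromen-2-yl]methyl}-4,6-dihydroxybenzoic acid, via open-chain diketo acid 15 (not isolated)
Conditions: H2 (1 atm), 10 % Pd/C, EtOAc–THF (no alcohol), rt, stopped at the calculated uptake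
Reagents that add atoms: none
Why: Heterogeneous hydrogenolysis removes four benzyl ethers and the benzyl ester under neutral conditions, and the freed C8a phenol adds to the C2 ketone (6-exo-trig hemiketalisation) to close the dihydropyranone ring; with no chiral influence C2 forms racemic and is set in step 11.

**Step 11**
Reactants: 16 rac-2-{[5-heptyl-2,7-dihydroxy-4-oxo-3,4-dihydro-2H-chromen-2-yl]methyl}-4,6-dihydroxybenzoic acid
Product: 17 N,N-dimethyl-1-phenylethanaminium 2-{[(2R)-5-heptyl-2,7-dihydroxy-4-oxo-3,4-dihydro-2H-chromen-2-yl]methyl}-4,6-dihydroxybenzoate (crystalline salt)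
Conditions: PhCH(CH3)N(CH3)2 (1.05 equiv, the enantiomer that crystallises with the (2R)-acid), MeCN, 40 → 5 °C, seeded slurry aged until the liquor is depleted; filtration
Reagents that add atoms: N,N-dimethyl-1-phenylethylamine, CC(N(C)C)c1ccccc1
Why: Proposed new method: in solution the two C2 epimers of the salt interconvert through the ring-opened diketone 15 (retro-hemiketalisation, catalysed by the carboxylate/ammonium buffer) while only the less soluble diastereomeric salt leaves the equilibrium as crystals, so the whole batch drains into one configuration at C2. A chiral acid catalyst alone could not do this because the two enantiomers are equal in energy, whereas the diastereomeric lattice supplies a thermodynamic bias, and a tertiary amine is used so that no enaminone can form with the diketone. The closest known reaction types are crystallisation-induced diastereomer transformation of lactols, crystallisation of mutarotating hemiacetals as one anomer, and classical salt resolution of carboxylic acids.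

**Step 12**
Reactants: 17 N,N-dimethyl-1-phenylethanaminium salt of the (2R)-acid
Product: 18 2-{[(2R)-5-heptyl-2,7-dihydroxy-4-oxo-3,4-dihydro-2H-chromen-2-yl]methyl}-4,6-dihydroxybenzoic acid (target)
Conditions: EtOAc / 0.5 M aq. HCl, 0 °C, brief; dry, evaporate below 10 °C; store as a solid at −20 °C
Reagents that add atoms: none
Why: This salt break is a plain proton transfer that touches no bond at C2, and cold, short, biphasic handling keeps ring opening, and with it racemisation and dehydration to the chromone, slow.

**Compound list**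
1 | resorcinol | Oc1cccc(O)c1 | starting material
2 | 1,3-bis(benzyloxy)benzene | c1ccc(COc2cccc(OCc3ccccc3)c2)cc1 | intermediate
3 | 2,4-bis(benzyloxy)-1-iodobenzene | Ic1ccc(OCc2ccccc2)cc1OCc1ccccc1 | intermediate
4 | orsellinic acid | Cc1cc(O)cc(O)c1C(=O)O | starting material
5 | benzyl 2,4-bis(benzyloxy)-6-methylbenzoate | Cc1cc(OCc2ccccc2)cc(OCc2ccccc2)c1C(=O)OCc1ccccc1 | intermediate
6 | benzyl 2,4-bis(benzyloxy)-6-(lithiomethyl)benzoate | [Li]Cc1cc(OCc2ccccc2)cc(OCc2ccccc2)c1C(=O)OCc1ccccc1 | intermediate
7 | 2-[3,5-bis(benzyloxy)-2-(benzyloxycarbonyl)phenyl]acetic acid | OC(=O)Cc1cc(OCc2ccccc2)cc(OCc2ccccc2)c1C(=O)OCc1ccccc1 | intermediate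
8 | benzyl 2,4-bis(benzyloxy)-6-{2-[methoxy(methyl)amino]-2-oxoethyl}benzoate | CON(C)C(=O)Cc1cc(OCc2ccccc2)cc(OCc2ccccc2)c1C(=O)OCc1ccccc1 | intermediate
9 | benzyl 2,4-bis(benzyloxy)-6-(2-oxobut-3-en-1-yl)benzoate | C=CC(=O)Cc1cc(OCc2ccccc2)cc(OCc2ccccc2)c1C(=O)OCc1ccccc1 | intermediate
10 | 1-bromoheptane | CCCCCCCBr | starting material
11 | benzyl 2,4-bis(benzyloxy)-6-[(3E)-4-(2,4-bis(benzyloxy)-6-heptylphenyl)-2-oxobut-3-en-1-yl]benzoate | CCCCCCCc1cc(OCc2ccccc2)cc(OCc2ccccc2)c1/C=C/C(=O)Cc1cc(OCc2ccccc2)cc(OCc2ccccc2)c1C(=O)OCc1ccccc1 | intermediate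
12 | benzyl 2,4-bis(benzyloxy)-6-[4-(2,4-bis(benzyloxy)-6-heptylphenyl)-2-oxo-4-(4,4,5,5-tetramethyl-1,3,2-dioxaborolan-2-yl)butyl]benzoate (racemic) | CCCCCCCc1cc(OCc2ccccc2)cc(OCc2ccccc2)c1C(CC(=O)Cc1cc(OCc2ccccc2)cc(OCc2ccccc2)c1C(=O)OCc1ccccc1)B1OC(C)(C)C(C)(C)O1 | intermediate
13 | benzyl 2,4-bis(benzyloxy)-6-[4-(2,4-bis(benzyloxy)-6-heptylphenyl)-4-hydroxy-2-oxobutyl]benzoate (racemic) | CCCCCCCc1cc(OCc2ccccc2)cc(OCc2ccccc2)c1C(O)CC(=O)Cc1cc(OCc2ccccc2)cc(OCc2ccccc2)c1C(=O)OCc1ccccc1 | intermediate
14 | benzyl 2,4-bis(benzyloxy)-6-[4-(2,4-bis(benzyloxy)-6-heptylphenyl)-2,4-dioxobutyl]benzoate | CCCCCCCc1cc(OCc2ccccc2)cc(OCc2ccccc2)c1C(=O)CC(=O)Cc1cc(OCc2ccccc2)cc(OCc2ccccc2)c1C(=O)OCc1ccccc1 | intermediate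
15 | 2-[4-(2-heptyl-4,6-dihydroxyphenyl)-2,4-dioxobutyl]-4,6-dihydroxybenzoic acid | CCCCCCCc1cc(O)cc(O)c1C(=O)CC(=O)Cc1cc(O)cc(O)c1C(=O)O | intermediate
16 | rac-2-{[5-heptyl-2,7-dihydroxy-4-oxo-3,4-dihydro-2H-chromen-2-yl]methyl}-4,6-dihydroxybenzoic acid | CCCCCCCc1cc(O)cc2c1C(=O)CC(O)(Cc1cc(O)cc(O)c1C(=O)O)O2 | intermediate
17 | N,N-dimethyl-1-phenylethanaminium salt of the (2R)-acid (one diastereomer; the structures do not show the hand of the amine) | CCCCCCCc1cc(O)cc2c1C(=O)C[C@@](O)(Cc1cc(O)cc(O)c1C(=O)[O-])O2.CC([NH+](C)C)c1ccccc1 | intermediate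
18 | 2-{[(2R)-5-heptyl-2,7-dihydroxy-4-oxo-3,4-dihydro-2H-chromen-2-yl]methyl}-4,6-dihydroxybenzoic acid | CCCCCCCc1cc(O)cc2c1C(=O)C[C@@](O)(Cc1cc(O)cc(O)c1C(=O)O)O2 | target

**Total step count:** 12.
**Longest linear sequence:** 10 (steps 3–12, from orsellinic acid 4).

**Steps most likely to fail**

Step 11. The salt may oil out instead of nucleating, both C2 epimers may co-crystallise as a solid solution, or slow loss of water from the hemiketal may compete during ageing. The fallback sets out from 16 and uses known chemistry. Preparative chiral supercritical-fluid chromatography is run on an immobilised amylose tris(3,5-dimethylphenylcarbamate) phase (CO2/MeCN, no additive, column held at 10–15 °C). It delivers 18 directly and bypasses 17. The unwanted 2-{[(2S)-5-heptyl-2,7-dihydroxy-4-oxo-3,4-dihydro-2H-chromen-2-yl]methyl}-4,6-dihydroxybenzoic acid F1 is left in wet THF with a trace of Et3N until it has re-equilibrated to 16, and is then re-injected. The fallback rejoins the route at 18.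

Step 7. Base-mediated consumption of the enolisable vinyl ketone (self-Michael oligomerisation, enolate attack on the neighbouring ester, C-alkylation by the bromide) may outpace its Heck capture. Heck coupling may also occur before ortho-alkylation. The fallback sets out from 3 and 10 and moves the union with ring B out of the palladium step. The same Pd(OAc)2/P(2-furyl)3/norbornene/K2CO3 system is run with commercial, non-enolisable N-methoxy-N-methylacrylamide (C=CC(=O)N(C)OC). This gives (2E)-3-[2,4-bis(benzyloxy)-6-heptylphenyl]-N-methoxy-N-methylprop-2-enamide F2. The benzylic lithium species 6, made from 5 with LiN(i-Pr)2 at −78 °C, is then added to F2. The crowded β-carbon disfavours 1,4-addition, and the chelated adduct survives until a cold AcOH quench. The fallback rejoins the route at 11 and makes steps 4–6 unnecessary.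

Step 8. Conjugate borylation may be sluggish at a β-carbon flanked by two ortho substituents. Elimination or retro-aldol cleavage of the aldol may also occur during the basic oxidative work-up. The fallback sets out from 11. Weitz–Scheffer epoxidation (t-BuOOH, DBU, toluene, 0 °C → rt), with its small nucleophile, gives racemic benzyl 2,4-bis(benzyloxy)-6-{2-[trans-3-(2,4-bis(benzyloxy)-6-heptylphenyl)oxiran-2-yl]-2-oxoethyl}benzoate F3. This is isomerised by zerovalent palladium (Pd(PPh3)4, dppe, toluene, 90 °C), the known conversion of α,β-epoxy ketones into β-diketones. The fallback rejoins the route at 14 and skips 12 and 13.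

**Further compounds**
F1 | step 11 | 2-{[(2S)-5-heptyl-2,7-dihydroxy-4-oxo-3,4-dihydro-2H-chromen-2-yl]methyl}-4,6-dihydroxybenzoic acid | CCCCCCCc1cc(O)cc2c1C(=O)C[C@](O)(Cc1cc(O)cc(O)c1C(=O)O)O2
F2 | step 7 | (2E)-3-[2,4-bis(benzyloxy)-6-heptylphenyl]-N-methoxy-N-methylprop-2-enamide | CCCCCCCc1cc(OCc2ccccc2)cc(OCc2ccccc2)c1/C=C/C(=O)N(C)OC
F3 | step 8 | benzyl 2,4-bis(benzyloxy)-6-{2-[trans-3-(2,4-bis(benzyloxy)-6-heptylphenyl)oxiran-2-yl]-2-oxoethyl}benzoate (racemic, one enantiomer drawn) | CCCCCCCc1cc(OCc2ccccc2)cc(OCc2ccccc2)c1[C@@H]3[C@H](O3)C(=O)Cc1cc(OCc2ccccc2)cc(OCc2ccccc2)c1C(=O)OCc1ccccc1
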